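**Route outline**

- Retrosynthetic cuts: the phenolic O–acetyl and O5–acetyl bonds; C1–H back to a benzylic C1–O5 bond; C3–OAc back to the epimeric ring alcohol; C1–O5 and C1–C2 together (Prins) to vanillin acetate and (S)-hept-1-en-4-ol; C4–C5 to butanal and an allyl nucleophile.
- Enabling feature: O5 is 1,5 to the benzylic carbon C1 and 1,3 to O3, so O5–C5–C4–C3–C2–C1 can be closed as a temporary 2-aryl-tetrahydropyran whose C1–O5 bond is benzylic and can be cut again by hydrogenolysis; the guaiacol ring is bought intact.
- Forward order: allylboration joins C4–C5; the Prins step joins arene-bearing C1 to the chain and closes the only (temporary) ring; ester exchange and inversion at C3 are done on the ring; hydrogenolysis reopens it; acetylation and phenol release finish.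
- Stereochemistry: C5 (S) comes from the reagent-controlled allylboration and its C–O bond is never broken; C3 comes from 1,3-induction in the Prins chair followed by one Mitsunobu inversion to the syn (3R,5S) array; the C1 stereocenter is transient.

Key step: step 2

Numbering used throughout (target chain): C1 = benzylic CH2, C3 and C5 = acetoxy carbons (O3, O5 their oxygens), C8 = methyl end.

Assumption: the allylborane carrying isopinocampheyl groups from (−)-α-pinene is taken to attack the Re face of unbranched aliphatic aldehydes, which gives the S carbinol here; this is to be checked on alcohol 6 by Mosher ester analysis before it is carried on, and the antipodal reagent would be used if the check said otherwise.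

**Step 1**
Reactants: 1 butanal; 2 allylmagnesium bromide; 3 (+)-B-methoxydiisopinocampheylborane (from (−)-α-pinene)
Product: 6 (S)-hept-1-en-4-ol, via (+)-B-allyldiisopinocampheylborane 4 (not isolated), via borinate ester 5 (not isolated)
Conditions: 3 + 2, Et2O, 0 °C to rt; then 1, −78 °C; then NaOH, aq. H2O2, rt
Reagents that add atoms: none
Why: Brown asymmetric allylboration, in which 2 and 3 give allylborane 4, which transfers allyl to the Re face of butanal through a closed six-membered chair transition state controlled by the isopinocampheyl groups, setting C5 as S, and alkaline peroxide then releases 6 from borinate 5.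

**Step 2**
Reactants: 6 (S)-hept-1-en-4-ol; 7 vanillin acetate (4-formyl-2-methoxyphenyl acetate)
Product: 10 (2S,4R,6S)-2-(4-acetoxy-3-methoxyphenyl)-6-propyltetrahydro-2H-pyran-4-yl trifluoroacetate (all-cis), via (E)-oxocarbenium ion 8 (not isolated), via tetrahydropyran-4-yl cation 9 (not isolated)
Conditions: CF3CO2H (excess), CH2Cl2, 0 °C to rt; concentrate (toluene azeotrope), crude used directly
Reagents that add atoms: trifluoroacetic acid, OC(=O)C(F)(F)F
Why: Prins cyclization, in which acid condenses 6 and 7 to the (E)-oxocarbenium ion 8, whose terminal alkene carbon (future C2) attacks the cationic carbon (future C1) while the internal alkene carbon (future C3) takes up the charge as cation 9, which trifluoroacetate captures. The closest known reaction type is the trifluoroacetic acid-mediated Prins cyclization of homoallylic alcohols with aryl aldehydes to all-cis 2,6-disubstituted tetrahydropyran-4-yl esters. The tetrahydropyran ring O5–C5–C4–C3–C2–C1 closes in a 6-endo-trig mode through a chair transition state, and the guaiacol ring is carried in unchanged. The new stereocenter at C1 is set cis to the propyl group because the E geometry of 8 and the equatorial propyl group place the aryl group equatorial, and the new stereocenter at C3 is set cis to both because trifluoroacetate adds equatorially to the delocalized cation 9 (1,3-induction from C5 relayed by the chair). The step needs the all-cis arrangement and no erosion of the C5 configuration by 2-oxonia-Cope rearrangement, side-chain exchange or benzylic ionization. These are secured by the equatorial propyl group on a non-benzylic carbinol carbon, by the aryl-conjugated oxocarbenium ion being the more stable partner of the 2-oxonia-Cope pair, and by the acetylated, less electron-rich phenol.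

**Step 3**
Reactants: 10 all-cis tetrahydropyranyl trifluoroacetate
Product: 11 4-[(2S,4R,6S)-4-hydroxy-6-propyltetrahydro-2H-pyran-2-yl]-2-methoxyphenyl acetate (equatorial hydroxyl)
Conditions: NaHCO3, MeOH/H2O, 0 °C, short reaction time
Reagents that add atoms: none
Why: Chemoselective ester solvolysis, since the trifluoroacetyl carbonyl is far more electrophilic than that of the aryl acetate, so brief bicarbonate treatment at 0 °C should free the C3 hydroxyl by acyl–oxygen cleavage without touching the phenolic acetate or any stereocenter.

**Step 4**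
Reactants: 11 all-cis tetrahydropyran-4-ol
Product: 13 4-[(2S,4S,6S)-4-acetoxy-6-propyltetrahydro-2H-pyran-2-yl]-2-methoxyphenyl acetate (axial 4-acetate), via alkoxyphosphonium acetate 12 (not isolated)
Conditions: AcOH, PPh3, DIAD, THF, 0 °C to rt
Reagents that add atoms: acetic acid, CC(=O)O
Why: Mitsunobu esterification, in which the equatorial hydroxyl is activated as alkoxyphosphonium ion 12 and displaced by acetate in an SN2 reaction along the axial trajectory (flanked only by axial hydrogens), inverting C3 to the configuration that becomes 3R, syn to C5, and installing the final C3 acetate at the same time.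

**Step 5**
Reactants: 13 axial acetate
Product: 14 (3R,5S)-1-(4-acetoxy-3-methoxyphenyl)-5-hydroxyoctan-3-yl acetate
Conditions: H2 (1–4 atm), Pd(OH)2/C, EtOAc/AcOH, rt
Reagents that add atoms: none
Why: Catalytic hydrogenolysis of a benzylic C–O bond, which should cleave the ring C1–O5 bond, turn C1 into the benzylic CH2 and release the C5 hydroxyl with its C–O bond and configuration untouched, while alkyl and aryl acetates are inert and any 1,3-acetyl migration between O3 and O5 is harmless because both oxygens carry acetates after step 6.

**Step 6**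
Reactants: 14 open-chain hydroxy acetate
Product: 15 (3R,5S)-1-(4-acetoxy-3-methoxyphenyl)octane-3,5-diyl diacetate (triacetate)
Conditions: Ac2O, pyridine, DMAP (cat.), CH2Cl2, rt
Reagents that add atoms: acetic anhydride, CC(=O)OC(C)=O
Why: Nucleophile-catalyzed O-acylation of the secondary C5 alcohol, which reacts only at the O–H bond and so retains configuration, and which converges any acetyl-migration isomers of 14 on the single triacetate.

**Step 7**
Reactants: 15 triacetate
Product: 16 (3R,5S)-1-(4-hydroxy-3-methoxyphenyl)octane-3,5-diyl diacetate (target)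
Conditions: pyrrolidine, CH2Cl2, 0 °C
Reagents that add atoms: none
Why: Chemoselective aminolysis of an aryl ester, since phenoxide is a far better leaving group than a secondary alkoxide, so pyrrolidine at 0 °C should remove only the phenolic acetate and leave both secondary acetates and both stereocenters unchanged.

**Compound list**

1 | butanal | CCCC=O | starting material
2 | allylmagnesium bromide | C=CC[Mg]Br | starting material
3 | (+)-B-methoxydiisopinocampheylborane (isopinocampheyl groups from (−)-α-pinene) | COB([C@H]1C[C@H]2C[C@@H]([C@@H]1C)C2(C)C)[C@H]1C[C@H]2C[C@@H]([C@@H]1C)C2(C)C | starting material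
4 | (+)-B-allyldiisopinocampheylborane (same isopinocampheyl groups as 3) | C=CCB([C@H]1C[C@H]2C[C@@H]([C@@H]1C)C2(C)C)[C@H]1C[C@H]2C[C@@H]([C@@H]1C)C2(C)C | intermediate
5 | (4S)-hept-1-en-4-yl diisopinocampheylborinate | CCC[C@@H](CC=C)OB([C@H]1C[C@H]2C[C@@H]([C@@H]1C)C2(C)C)[C@H]1C[C@H]2C[C@@H]([C@@H]1C)C2(C)C | intermediate
6 | (S)-hept-1-en-4-ol | CCC[C@@H](CC=C)O | intermediate
7 | vanillin acetate (4-formyl-2-methoxyphenyl acetate) | COc1cc(C=O)ccc1OC(C)=O | starting material
8 | (E)-[(4-acetoxy-3-methoxyphenyl)methylidene][(4S)-hept-1-en-4-yl]oxonium trifluoroacetate | CCC[C@@H](CC=C)/[O+]=C/c1ccc(OC(C)=O)c(OC)c1.[O-]C(=O)C(F)(F)F | intermediate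
9 | 2,6-cis-2-(4-acetoxy-3-methoxyphenyl)-6-propyltetrahydropyran-4-yl cation (propyl-bearing carbon as in 6), trifluoroacetate counter-ion | O1[C@@H](CCC)C[CH+]C[C@H]1c2ccc(OC(C)=O)c(OC)c2.[O-]C(=O)C(F)(F)F | intermediate
10 | (2S,4R,6S)-2-(4-acetoxy-3-methoxyphenyl)-6-propyltetrahydro-2H-pyran-4-yl trifluoroacetate (all-cis) | O1[C@@H](CCC)C[C@@H](OC(=O)C(F)(F)F)C[C@H]1c2ccc(OC(C)=O)c(OC)c2 | intermediate
11 | 4-[(2S,4R,6S)-4-hydroxy-6-propyltetrahydro-2H-pyran-2-yl]-2-methoxyphenyl acetate (all-cis, equatorial OH) | O1[C@@H](CCC)C[C@@H](O)C[C@H]1c2ccc(OC(C)=O)c(OC)c2 | intermediate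
12 | {[(2S,4R,6S)-2-(4-acetoxy-3-methoxyphenyl)-6-propyltetrahydro-2H-pyran-4-yl]oxy}triphenylphosphonium acetate | O1[C@@H](CCC)C[C@@H](O[P+](c2ccccc2)(c2ccccc2)c2ccccc2)C[C@H]1c1ccc(OC(C)=O)c(OC)c1.CC(=O)[O-] | intermediate
13 | 4-[(2S,4S,6S)-4-acetoxy-6-propyltetrahydro-2H-pyran-2-yl]-2-methoxyphenyl acetate (2,6-cis, axial 4-acetate) | O1[C@@H](CCC)C[C@H](OC(C)=O)C[C@H]1c2ccc(OC(C)=O)c(OC)c2 | intermediate
14 | (3R,5S)-1-(4-acetoxy-3-methoxyphenyl)-5-hydroxyoctan-3-yl acetate | O[C@@H](CCC)C[C@H](OC(C)=O)CCc1ccc(OC(C)=O)c(OC)c1 | intermediate
15 | (3R,5S)-1-(4-acetoxy-3-methoxyphenyl)octane-3,5-diyl diacetate | CCC[C@@H](C[C@@H](CCc1ccc(OC(C)=O)c(OC)c1)OC(C)=O)OC(C)=O | intermediate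
16 | (3R,5S)-1-(4-hydroxy-3-methoxyphenyl)octane-3,5-diyl diacetate | CCC[C@@H](C[C@@H](CCc1ccc(O)c(OC)c1)OC(C)=O)OC(C)=O | target

**Step count and risks**

Total step count: 7. Longest linear sequence: 7 steps (from butanal).

Most likely to fail, in this order:

Step 2. The aryl-conjugated oxocarbenium ion may cyclize slowly enough for 2-oxonia-Cope rearrangement and side-chain exchange to compete, which would give symmetric tetrahydropyrans and erode the enantiomeric purity. Fallback: starting again from 6 and 7, a bromide-terminated Prins cyclization (InBr3 cat., Me3SiBr, CH2Cl2, 0 °C), in which fast low-temperature halide capture should outrun the exchange, would give the all-cis bromide 4-[(2S,4R,6S)-4-bromo-6-propyltetrahydro-2H-pyran-2-yl]-2-methoxyphenyl acetate F1. SN2 displacement of its equatorial bromide with CsOAc and 18-crown-6 in warm toluene would then invert C3 and return to the route at 13, bypassing steps 3 and 4.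

Step 4. Elimination of the alkoxyphosphonium ion to a dihydropyran, or sluggish displacement because acetic acid is a weak Mitsunobu acid, may cut into the inversion. Fallback: from 11, oxidation with Dess–Martin periodinane (CH2Cl2, rt) would give the ketone 4-[(2S,6S)-4-oxo-6-propyltetrahydro-2H-pyran-2-yl]-2-methoxyphenyl acetate F2. Reduction with LiBH(s-Bu)3 (THF, −78 °C), which delivers hydride equatorially, would give the axial alcohol 4-[(2S,4S,6S)-4-hydroxy-6-propyltetrahydro-2H-pyran-2-yl]-2-methoxyphenyl acetate F3. Acetylation (Ac2O, pyridine, DMAP) would return to the route at 13; a phenolic acetate lost to the hydride would be restored in that acetylation.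

Step 5. Cleavage of the cyclic benzylic ether bond may be slow on the catalyst surface, and forcing it risks saturation of the arene. Fallback (ionic instead of catalytic reduction): from 13, pyrrolidine (CH2Cl2, 0 °C) would free the phenol to give (2S,4S,6S)-2-(4-hydroxy-3-methoxyphenyl)-6-propyltetrahydro-2H-pyran-4-yl acetate F4. Et3SiH with BF3·OEt2 (CH2Cl2, −78 to 0 °C) would open the ring through the p-hydroxybenzyl (quinone-methide-type) cation at C1 and reduce it to (3R,5S)-5-hydroxy-1-(4-hydroxy-3-methoxyphenyl)octan-3-yl acetate F5; neither C3–O nor C5–O is broken. Exhaustive acetylation (Ac2O, pyridine, DMAP) would return to the route at 15.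

**Further compounds**

F1 | step 2 | 4-[(2S,4R,6S)-4-bromo-6-propyltetrahydro-2H-pyran-2-yl]-2-methoxyphenyl acetate | O1[C@@H](CCC)C[C@@H](Br)C[C@H]1c2ccc(OC(C)=O)c(OC)c2
F2 | step 4 | 4-[(2S,6S)-4-oxo-6-propyltetrahydro-2H-pyran-2-yl]-2-methoxyphenyl acetate | O1[C@@H](CCC)CC(=O)C[C@H]1c2ccc(OC(C)=O)c(OC)c2
F3 | step 4 | 4-[(2S,4S,6S)-4-hydroxy-6-propyltetrahydro-2H-pyran-2-yl]-2-methoxyphenyl acetate | O1[C@@H](CCC)C[C@H](O)C[C@H]1c2ccc(OC(C)=O)c(OC)c2
F4 | step 5 | (2S,4S,6S)-2-(4-hydroxy-3-methoxyphenyl)-6-propyltetrahydro-2H-pyran-4-yl acetate | O1[C@@H](CCC)C[C@H](OC(C)=O)C[C@H]1c2ccc(O)c(OC)c2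
F5 | step 5 | (3R,5S)-5-hydroxy-1-(4-hydroxy-3-methoxyphenyl)octan-3-yl acetate | O[C@@H](CCC)C[C@H](OC(C)=O)CCc1ccc(O)c(OC)c1
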